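Slowness comes first. Thursday's flask makes E at 3.89 mM min⁻¹ over its first 1.8 min, yet at 1.10 mM min⁻¹ between 3.1 min and 9.0 min, when E stands at 20.4 % of the Z charged.

| flask | Z | J | E | time |
|---|---|---|---|---|
| Thursday's | 80.0 mM | 96.0 mM |  |  |
| Saturday's | 40.0 mM | 96.0 mM |  |  |
| Monday's | 80.0 mM | 96.0 mM | 80.0 mM | 9.0 min |

| run | time / min | [E] / mM |
|---|---|---|
| Thursday's run | 0.36 | 1.8 |
| Thursday's run | 0.62 | 3.4 |
| Thursday's run | 1.1 | 4.9 |
| Thursday's run | 1.8 | 7.0 |
| Thursday's run | 3.1 | 9.8 |
| Thursday's run | 5.3 | 15.5 |
| Thursday's run | 9.0 | 16.3 |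
| Saturday's run | 0.36 | 2.9 |
| Saturday's run | 0.62 | 1.6 |
| Saturday's run | 1.1 | 2.5 |
| Saturday's run | 1.8 | 4.6 |
| Saturday's run | 3.1 | 7.6 |
| Saturday's run | 5.3 | 7.9 |
| Saturday's run | 9.0 | 11.4 |

(each reading ± 0.8 mM)

- apparent order in [Z] of the starting rate, round the charge of the Thursday's run (the rate where two percent of its Z have turned into E) (one fixed amount of E, the same in the runs compared)
- E in the Monday's run at 9.0 min, as a share of the Z charged

- Overall: Z + J -> E.
- Constant volume, constant temperature.
- A reading of a species includes what of it is bound.
- "The second partner" is J.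
- An order is taken over about fifteen percent of the charge, up and down.
- A share of E counts the E that was charged too.

Saturday's first 1.8 min give 2.56 mM min⁻¹, so I read an order in Z of 0.606, with the scatter of single readings. I take the late slowing as a loss of E, pseudo-first-order with constant λ. Holding formation at its early rate, with mean E of 13.1 mM over that stretch, I get λ = 0.214 min⁻¹. Formation and loss then balance at a ceiling E* = 18.2 mM. Saturday tests this: its ceiling and λ predict 10.2 mM at 9.0 min, and the reading is 11.4 mM.

I suppose the loss consumes J, so λ scales with J. Both runs start at 96.0 mM of J, so they do not show how formation depends on J, and I hold E* at its Thursday value purely as a working assumption of this reckoning. Thursday's J is near 82.9 mM; on Monday, I replace the falling J by a mean of 48.0 mM. The number is then Λ = λ(J̄/J)t, the count of E lifetimes in the time asked: 1.11. E relaxes from its charge toward E*, reaching 38.5 mM, or 48.2 % of the Z charged. The test: this implies J ends near 14.0 mM, a straight-line mean of 55.0 mM, not 48.0 mM, so one number holds roughly.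

The forecast, unlike me, gives 0.95 and 104 %, holding that the slowing “points to something depending on E, not time”. The flask gives 0.33 and 66.6 %, above my share by 18 percentage points.

    Z + 2 J → E + J (33.78 L² mol⁻² min⁻¹)
    E + J → G (2.166 L mol⁻¹ min⁻¹)
    Z + J ⇌ ZJ, settled at all times (14.30 L mol⁻¹)

On my ceiling, Monday's flask corresponds to Λ = 0.567, against my 1.11. Over its 9.0 min, the step making E and the step E + J → G ran side by side, with ZJ held in fast balance with Z and J, and E went from 80.0 mM to 53.3 mM.

The data are simulated for substances that don't exist; scatter was added.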